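**Plan**

1. Numbering: ring A = N4, C9a, C1, C2, C3; ring B = N4, C5–C9, C9a; ring C = C1, C9a, C9, C10, C11, C12; lactone D = O, C11, C12, C13, C14; lactone E = C18–C21 on C3; ethyl on C10. The enabling feature is that N4 is bonded to C5 and to the ring-fusion carbon C9a: rings A, B and C are a cis-fused decalin-5-one (ring C plus the carbocycle C5–C9a) with nitrogen slipped in between C5 and C9a, and C2 and the C10 ethyl group stand on the face away from that carbocycle.
2. Retrosynthesis: take off the N-oxide oxygen, restore C5=O, remove both methyl groups (C13, C20), open lactone D (O–C14, C12–C13), add a temporary silyloxy group at C8, then cut C9–C10, C9a–C1, N4–C5 and N4–C9a at once to a 2-silyloxydiene azide and a 4-silyloxycyclohexenone; the diene is cut at C12=C1 (cross-metathesis), C3–N and C2–C3 back to a lactone aldehyde.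
3. Forward: lactone E comes ready-made from the chiral pool; ring C closes by exo Diels–Alder addition and rings A and B by azido-Schmidt ring expansion in the same flask; lactone D follows (C12 alkylation, C11 reduction); then C8 deoxygenation, both methyl groups, lactam-to-amine reduction and N-oxidation.
4. Stereochemistry: C18 from lactone 1 (L-glutamic acid series); C3 by reagent-controlled allylboration, then Mitsunobu inversion; C9 and C9a from attack anti to the C8 silyloxy group; C1 and C10 from exo topology and diene geometry; C12 and C11 by substrate control; C13 and C20 together by kinetic protonation of both lactone enolates; N4 by oxidation of the lone pair anti to lactone E.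
5. Lactone E is carried without its methyl group, because the enolate steps that build lactone D would over-alkylate or scramble C20; both methyl groups go on in one step and are set in one step.

Key step: step 8

Assumption: the lithium amide of (S,S)-bis(1-phenylethyl)amine desymmetrises ketone 9 in the sense known for 4-tert-butylcyclohexanone, giving the (R)-enol silane 10; if the sense is opposite, the (R,R)-amine is used.

**Route**

Step 1
Reactants: 1 (S)-5-(hydroxymethyl)dihydrofuran-2(3H)-one
Product: 2 (S)-5-oxotetrahydrofuran-2-carbaldehyde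
Conditions: Dess–Martin periodinane, CH2Cl2, 0 °C → rt; filtered, used crude
Reagents that add atoms: none
Why: Dess–Martin oxidation of the primary alcohol under neutral conditions leaves the lactone and the α-oxygenated stereocentre untouched, and the sensitive aldehyde is used without purification.

Step 2
Reactants: 2 (S)-5-oxotetrahydrofuran-2-carbaldehyde
Product: 4 (S)-5-[(R)-1-hydroxybut-3-en-1-yl]dihydrofuran-2(3H)-one, via borinate ester 3 (not isolated)
Conditions: (+)-Ipc2B(allyl) (reagent from (−)-α-pinene, 1.3 equiv), Et2O, −78 °C; then NaBO3·4H2O, THF/H2O, rt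
Reagents that add atoms: (+)-B-allyldiisopinocampheylborane, C=CCB([C@H]1C[C@H]2C[C@@H]([C@@H]1C)C2(C)C)[C@H]1C[C@H]2C[C@@H]([C@@H]1C)C2(C)C
Why: Brown allylboration through a chair six-membered transition state, in which this reagent enantiomer delivers allyl to the aldehyde face that gives the (R)-carbinol, the same face the Felkin–Anh model favours for the α-acyloxy aldehyde (anti product), so reagent and substrate control reinforce each other; perborate cleaves the borinate without opening the lactone.

Step 3
Reactants: 4 (S)-5-[(R)-1-hydroxybut-3-en-1-yl]dihydrofuran-2(3H)-one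
Product: 5 (S)-5-[(S)-1-azidobut-3-en-1-yl]dihydrofuran-2(3H)-one
Conditions: PPh3, DIAD, (PhO)2P(O)N3, THF, 0 °C → rt
Reagents that add atoms: diphenylphosphoryl azide, [N-]=[N+]=NP(=O)(Oc1ccccc1)Oc1ccccc1
Why: Mitsunobu azidation, in which azide displaces the oxyphosphonium of the secondary alcohol by SN2, inverting C3 from R to S.

Step 4
Reactants: 5 (S)-5-[(S)-1-azidobut-3-en-1-yl]dihydrofuran-2(3H)-one; 6 hex-1-en-3-one
Product: 7 (S)-5-[(S,E)-1-azido-5-oxooct-3-en-1-yl]dihydrofuran-2(3H)-one
Conditions: 6 (3 equiv), Hoveyda–Grubbs second-generation catalyst, (H2IMes)Cl2Ru=CH(C6H4-2-OiPr) (5 mol %), CH2Cl2, 40 °C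
Reagents that add atoms: none
Why: Olefin cross-metathesis between a terminal alkene and a slowly homodimerising vinyl ketone gives the E-enone under thermodynamic control, and the phosphine-free catalyst avoids Staudinger reduction of the azide.

Step 5
Reactants: 7 (S)-5-[(S,E)-1-azido-5-oxooct-3-en-1-yl]dihydrofuran-2(3H)-one
Product: 8 (S)-5-[(1S,3E,5Z)-1-azido-5-(trimethylsilyloxy)octa-3,5-dien-1-yl]dihydrofuran-2(3H)-one
Conditions: TMSOTf (1.2 equiv), Et3N (2 equiv), Et2O, 0 °C; used crude
Reagents that add atoms: trimethylsilyl trifluoromethanesulfonate, C[Si](C)(C)OS(=O)(=O)C(F)(F)F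
Why: Soft enolisation of the enone at the α'-methylene C10 gives the cross-conjugated 2-silyloxydiene as the Z enol ether (ethyl cis to oxygen, away from the vinyl arm), while the less readily enolised lactone is left alone at this stoichiometry and temperature.

Step 6
Reactants: 9 4-(tert-butyldimethylsilyloxy)cyclohexan-1-one
Product: 10 (R)-tert-butyldimethyl{[4-(trimethylsilyloxy)cyclohex-3-en-1-yl]oxy}silane
Conditions: (S,S)-bis(1-phenylethyl)amine, n-BuLi, TMSCl (in situ quench), THF, −100 → −78 °C
Reagents that add atoms: chlorotrimethylsilane, C[Si](C)(C)Cl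
Why: Enantioselective deprotonation of a prochiral 4-substituted cyclohexanone by a C2-symmetric chiral lithium amide with internal silyl quench distinguishes the two enantiotopic α-methylene groups and so fixes the silyloxy-bearing carbon as R; any enantiomeric material carried on becomes a separable diastereomer of 14.

Step 7
Reactants: 10 (R)-tert-butyldimethyl{[4-(trimethylsilyloxy)cyclohex-3-en-1-yl]oxy}silane
Product: 11 (R)-4-(tert-butyldimethylsilyloxy)cyclohex-2-en-1-one
Conditions: Pd(OAc)2 (1.05 equiv), MeCN, rt
Reagents that add atoms: none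
Why: Saegusa–Ito oxidation, in which the enol silane is palladated and β-hydride elimination places the double bond on the side where the enol ether was, so the silyloxy stereocentre is not touched.

Step 8
Reactants: 8 (S)-5-[(1S,3E,5Z)-1-azido-5-(trimethylsilyloxy)octa-3,5-dien-1-yl]dihydrofuran-2(3H)-one; 11 (R)-4-(tert-butyldimethylsilyloxy)cyclohex-2-en-1-one
Product: 14 tricyclic keto lactam (rings A, B and C; C5 lactam, C11 ketone, 8R silyloxy group, C10 ethyl, unmethylated lactone E on C3; H9 and H9a cis, H1 trans to H9a, C2 and ethyl cis; C1, C3, C9, C9a, C10, C18 as in the target), via Diels–Alder adduct 12 (not isolated), via azidohydrin 13 (not isolated)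
Conditions: 8 (1.3 equiv), SnCl4 (2.5 equiv), CH2Cl2, −78 °C → rt; aq. NaHCO3
Reagents that add atoms: none
Why: SnCl4 binds the enone carbonyl and the 2-silyloxydiene adds in a concerted, asynchronous [4+2] step, its enol-ether terminus C10 bonding to the β-carbon C9 and C1 to the α-carbon C9a, which closes ring C by intermolecular cycloaddition and gives cis-decalone 12. The azide on C3 then adds to the tin-activated C5 ketone (6-exo-trig onto C=O) to give the six-membered azidohydrin 13, and C9a, antiperiplanar to the departing N2, shifts from C5 to nitrogen with retention, forming N4–C9a and leaving N4–C5 as the amide bond; this one 1,2-shift contracts the azidohydrin ring to pyrrolidine ring A and expands the cyclohexanone to the seven-membered lactam ring B, and work-up hydrolyses the enol ether to the C11 ketone. The closest known reaction type is the Lewis-acid-promoted domino Diels–Alder/intramolecular azido-Schmidt reaction of silyloxydiene azides with cyclohex-2-enone. C9 and C9a are set by attack on the enone face anti to the pseudoaxial C8 silyloxy group (cis fusion follows from the cis dienophile), and C1 and C10 by suprafacial addition of the (3E,5Z)-diene, which puts C2 and ethyl cis, together with the exo topology, which puts both trans to the carbocycle. The step needs para regiochemistry (secured by the 2-silyloxy group), exo selectivity (favoured by SnCl4 for this diene class), facial selectivity on the enone (supplied by the C8 group, since the remote C3 centre cannot bias the diene) and migration of C9a rather than C6 (the tether starts next to C9a, so only the fused lactam is reachable). C11, which the azide could also reach through a six-membered ring, stays masked as its enol ether or tin enolate while the Schmidt step runs, so only C5 is attacked.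

Step 9
Reactants: 14 tricyclic keto lactam
Product: 16 C12-(2-ethoxy-2-oxoethyl) keto lactam (new arm on C12 trans to C2, otherwise as 14), via lithium enolate 15 (not isolated)
Conditions: LiN(SiMe3)2 (1.05 equiv), THF, −78 °C; BrCH2CO2Et, −78 → −30 °C
Reagents that add atoms: ethyl bromoacetate, CCOC(=O)CBr
Why: Kinetic enolate alkylation, in which the ketone C12 methylene is deprotonated faster than the tertiary C10–H or the less acidic lactone and lactam α-positions, and the bromoacetate enters anti to the axial C10 ethyl group so that the arm ends up equatorial, trans to C2.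

Step 10
Reactants: 16 C12-(2-ethoxy-2-oxoethyl) keto lactam
Product: 18 tetracyclic lactam with cis-fused lactone D (O on C11 cis to C13 on C12, unmethylated), 8R silyloxy group and unmethylated lactone E, via hydroxy ester 17 (not isolated)
Conditions: NaBH4, MeOH, −40 → 0 °C; then PPTS (cat.), toluene, 60 °C
Reagents that add atoms: none
Why: Borohydride reduction from the face opposite the axial C9–C8 bond of ring B and the C12 arm gives the axial C11 alcohol cis to that arm, which closes to the cis-fused γ-lactone by acid-catalysed 5-exo-trig transesterification; lactone E and the lactam are inert to NaBH4 at this temperature.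

Step 11
Reactants: 18 tetracyclic silyloxy lactam
Product: 19 C8 alcohol (8R; otherwise as 18)
Conditions: HF·pyridine, THF, 0 °C → rt
Reagents that add atoms: none
Why: Fluoride-mediated silyl ether cleavage under mildly acidic conditions that do not touch lactones or lactam.

Step 12
Reactants: 19 C8 alcohol
Product: 20 C8 O-(imidazol-1-ylthiocarbonyl) derivative of 19
Conditions: 1,1'-thiocarbonyldiimidazole, DMAP (cat.), 1,2-dichloroethane, 70 °C
Reagents that add atoms: 1,1'-thiocarbonyldiimidazole, S=C(n1ccnc1)n1ccnc1
Why: Thioacylation of the secondary alcohol gives the thiocarbonyl derivative required for radical deoxygenation.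

Step 13
Reactants: 20 C8 O-(imidazol-1-ylthiocarbonyl) derivative
Product: 21 13,20-bis(demethyl) lactam (C8 now CH2; lactones D and E unmethylated; C5 lactam)
Conditions: Bu3SnH, AIBN (cat.), toluene, 100 °C
Reagents that add atoms: none
Why: Barton–McCombie deoxygenation, in which the stannyl radical adds to C=S, the secondary C8 radical is released and takes hydrogen from the stannane, removing the centre that was only needed to steer step 8.

Step 14
Reactants: 21 13,20-bis(demethyl) C5 lactam
Product: 23 13,20-bis-epi C5 lactam (C13 methyl trans to C1, C20 methyl trans to the C18 substituent), via dilithium bis-enolate 22 (not isolated)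
Conditions: LiN(SiMe3)2 (2.3 equiv), THF, −78 °C; MeI (excess), −78 → −40 °C
Reagents that add atoms: iodomethane, CI
Why: Double lactone enolate alkylation, in which the silylamide deprotonates both γ-lactones but not the less acidic lactam and each enolate takes methyl on its open face (convex face of lactone D, face anti to the C18 substituent in lactone E); the resulting bis-epi arrangement is of no consequence because step 15 resets both centres.

Step 15
Reactants: 23 13,20-bis-epi C5 lactam
Product: 25 C5 lactam (13R, methyl cis to C1; 20S, methyl cis to the C18 substituent), via dilithium bis-enolate 24 (not isolated)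
Conditions: LiN(iPr)2 (3 equiv), THF, −78 °C; then 2,6-di-tert-butyl-4-methylphenol in THF, −78 °C
Reagents that add atoms: none
Why: Epimerisation by deprotonation and kinetic protonation, in which the bulky phenol delivers the proton to the same open faces that took methyl in step 14, pushing the C13 methyl onto the concave face of lactone D and the C20 methyl cis to the C18 substituent; any lactam α-proton removed is returned without consequence because C6 is not stereogenic.

Step 16
Reactants: 25 C5 lactam
Product: 26 C5 thiolactam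
Conditions: Lawesson's reagent (0.6 equiv), toluene, 80 °C
Reagents that add atoms: Lawesson's reagent, COc1ccc(cc1)P1(=S)SP(=S)(S1)c1ccc(OC)cc1
Why: Thionation with Lawesson's reagent, where the electron-rich lactam carbonyl reacts far faster than the two lactone carbonyls.

Step 17
Reactants: 26 C5 thiolactam
Product: 27 tertiary amine
Conditions: Raney Ni (W-2 grade, washed to neutrality), EtOH, rt
Reagents that add atoms: none
Why: Reductive desulfurisation of the thiolactam gives the tertiary amine under neutral conditions that keep both α-methyl lactone centres intact.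

Step 18
Reactants: 27 tertiary amine
Product: 28 target
Conditions: mCPBA (1.05 equiv), CH2Cl2, 0 °C; filtration through basic alumina
Reagents that add atoms: 3-chloroperoxybenzoic acid, OOC(=O)c1cccc(Cl)c1
Why: Electrophilic N-oxidation of the tertiary amine, with oxygen delivered to the lone pair on the face of ring A anti to lactone E on C3 (cis to H3, trans to H9a), which is the N4 configuration of the target.

**Compound list**

1 | (S)-5-(hydroxymethyl)dihydrofuran-2(3H)-one | OC[C@@H]1CCC(=O)O1 | starting material
2 | (S)-5-oxotetrahydrofuran-2-carbaldehyde | O=C[C@@H]1CCC(=O)O1 | intermediate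
3 | bis(isopinocampheyl)borinate ester of 4 | C=CC[C@@H](OB([C@H]2C[C@H]3C[C@@H]([C@@H]2C)C3(C)C)[C@H]2C[C@H]3C[C@@H]([C@@H]2C)C3(C)C)[C@@H]1CCC(=O)O1 | intermediate
4 | (S)-5-[(R)-1-hydroxybut-3-en-1-yl]dihydrofuran-2(3H)-one | C=CC[C@@H](O)[C@@H]1CCC(=O)O1 | intermediate
5 | (S)-5-[(S)-1-azidobut-3-en-1-yl]dihydrofuran-2(3H)-one | C=CC[C@H](N=[N+]=[N-])[C@@H]1CCC(=O)O1 | intermediate
6 | hex-1-en-3-one | CCCC(=O)C=C | starting material
7 | (S)-5-[(S,E)-1-azido-5-oxooct-3-en-1-yl]dihydrofuran-2(3H)-one | CCCC(=O)/C=C/C[C@H](N=[N+]=[N-])[C@@H]1CCC(=O)O1 | intermediate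
8 | (S)-5-[(1S,3E,5Z)-1-azido-5-(trimethylsilyloxy)octa-3,5-dien-1-yl]dihydrofuran-2(3H)-one | CC/C=C(O[Si](C)(C)C)/C=C/C[C@H](N=[N+]=[N-])[C@@H]1CCC(=O)O1 | intermediate
9 | 4-(tert-butyldimethylsilyloxy)cyclohexan-1-one | O=C1CCC(O[Si](C)(C)C(C)(C)C)CC1 | starting material
10 | (R)-tert-butyldimethyl{[4-(trimethylsilyloxy)cyclohex-3-en-1-yl]oxy}silane | C[Si](C)(C)OC1=CC[C@H](O[Si](C)(C)C(C)(C)C)CC1 | intermediate
11 | (R)-4-(tert-butyldimethylsilyloxy)cyclohex-2-en-1-one | O=C1C=C[C@H](O[Si](C)(C)C(C)(C)C)CC1 | intermediate
12 | Diels–Alder adduct: cis-decal-5-one with C11–C12 trimethylsilyl enol ether, C10 ethyl, C8 silyloxy group and the azido lactone chain on C1 | CC[C@@H]1[C@H]2[C@H](O[Si](C)(C)C(C)(C)C)CCC(=O)[C@H]2[C@H](C[C@H](N=[N+]=[N-])[C@@H]2CCC(=O)O2)C=C1O[Si](C)(C)C | intermediate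
13 | azidohydrin from N-to-C5 addition in 12, drawn as the alkoxide/aminodiazonium zwitterion (tin-bound in the flask; C5 drawn with N cis to C1) | CC[C@@H]1[C@H]2[C@H](O[Si](C)(C)C(C)(C)C)CC[C@]3([O-])[C@H]2[C@H](C[C@H](N3[N+]#N)[C@@H]2CCC(=O)O2)C=C1O[Si](C)(C)C | intermediate
14 | tricyclic keto lactam (C5 lactam, C11 ketone, 8R silyloxy, unmethylated lactone E) | CC[C@@H]1[C@H]2[C@H](O[Si](C)(C)C(C)(C)C)CCC(=O)N3[C@H]2[C@H](C[C@H]3[C@@H]2CCC(=O)O2)CC1=O | intermediate
15 | lithium C11–C12 enolate of 14 | [Li+].CC[C@@H]1[C@H]2[C@H](O[Si](C)(C)C(C)(C)C)CCC(=O)N3[C@H]2[C@H](C[C@H]3[C@@H]2CCC(=O)O2)C=C1[O-] | intermediate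
16 | C12-(2-ethoxy-2-oxoethyl) keto lactam | CC[C@@H]1[C@H]2[C@H](O[Si](C)(C)C(C)(C)C)CCC(=O)N3[C@H]2[C@H](C[C@H]3[C@@H]2CCC(=O)O2)[C@@H](CC(=O)OCC)C1=O | intermediate
17 | C11 hydroxy ester (OH cis to the C12 arm) | CC[C@@H]1[C@H]2[C@H](O[Si](C)(C)C(C)(C)C)CCC(=O)N3[C@H]2[C@H](C[C@H]3[C@@H]2CCC(=O)O2)[C@@H](CC(=O)OCC)[C@H]1O | intermediate
18 | tetracyclic lactam with lactone D, 8R silyloxy group, unmethylated lactones | CC[C@@H]1[C@H]2[C@H](O[Si](C)(C)C(C)(C)C)CCC(=O)N3[C@H]2[C@H](C[C@H]3[C@@H]2CCC(=O)O2)[C@@H]2[C@H]1OC(=O)C2 | intermediate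
19 | C8 alcohol of 18 | CC[C@@H]1[C@H]2[C@H](O)CCC(=O)N3[C@H]2[C@H](C[C@H]3[C@@H]2CCC(=O)O2)[C@@H]2[C@H]1OC(=O)C2 | intermediate
20 | C8 O-(imidazol-1-ylthiocarbonyl) derivative | CC[C@@H]1[C@H]2[C@H](OC(=S)n3ccnc3)CCC(=O)N3[C@H]2[C@H](C[C@H]3[C@@H]2CCC(=O)O2)[C@@H]2[C@H]1OC(=O)C2 | intermediate
21 | 13,20-bis(demethyl) C5 lactam | CC[C@@H]1[C@H]2CCCC(=O)N3[C@H]2[C@H](C[C@H]3[C@@H]2CCC(=O)O2)[C@@H]2[C@H]1OC(=O)C2 | intermediate
22 | dilithium bis-enolate of 21 | [Li+].[Li+].CC[C@@H]1[C@H]2CCCC(=O)N3[C@H]2[C@H](C[C@H]3[C@@H]2CC=C([O-])O2)[C@@H]2[C@H]1OC([O-])=C2 | intermediate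
23 | 13,20-bis-epi C5 lactam (13S, 20R) | CC[C@@H]1[C@H]2CCCC(=O)N3[C@H]2[C@H](C[C@H]3[C@@H]2C[C@@H](C)C(=O)O2)[C@@H]2[C@H]1OC(=O)[C@H]2C | intermediate
24 | dilithium bis-enolate of 23 | [Li+].[Li+].CC[C@@H]1[C@H]2CCCC(=O)N3[C@H]2[C@H](C[C@H]3[C@@H]2CC(C)=C([O-])O2)[C@@H]2[C@H]1OC([O-])=C2C | intermediate
25 | C5 lactam (13R, 20S) | CC[C@@H]1[C@H]2CCCC(=O)N3[C@H]2[C@H](C[C@H]3[C@@H]2C[C@H](C)C(=O)O2)[C@@H]2[C@H]1OC(=O)[C@@H]2C | intermediate
26 | C5 thiolactam | CC[C@@H]1[C@H]2CCCC(=S)N3[C@H]2[C@H](C[C@H]3[C@@H]2C[C@H](C)C(=O)O2)[C@@H]2[C@H]1OC(=O)[C@@H]2C | intermediate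
27 | tertiary amine | CC[C@@H]1[C@H]2CCCCN3[C@H]2[C@H](C[C@H]3[C@@H]2C[C@H](C)C(=O)O2)[C@@H]2[C@H]1OC(=O)[C@@H]2C | intermediate
28 | target | CC[C@@H]1[C@H]2CCCC[N@@+]3([O-])[C@H]2[C@H](C[C@H]3[C@@H]2C[C@H](C)C(=O)O2)[C@@H]2[C@H]1OC(=O)[C@@H]2C | target

**Step count**

Total: 18 steps. Longest linear sequence: 16 steps (steps 1–5, then 8–18); the enone branch (steps 6–7) joins at step 8.

**Steps most likely to fail**

Step 8. The labile trimethylsilyl dienyl ether may be lost before it cycloadds, or the exo and facial preferences may be too small when both Lewis-acid events run in one flask. Fallback: decouple the two events. Enone 7 is silylated with iPr3SiOTf/Et3N to the sturdier triisopropylsilyl dienyl ether F1. Et2AlCl at −78 °C, which promotes the cycloaddition but not the azide addition, joins F1 and 11 to the isolable cis-decalone silyl enol ether F2, and the exo, anti isomer is purified at this stage. TiCl4 in CH2Cl2 then brings about the azido-Schmidt ring expansion to the lactam silyl enol ether F3, and dilute HCl in THF frees the C11 ketone, which is compound 14.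

Step 15. Proton delivery may not be face-selective enough at one of the two enolates, or enolisation may be incomplete, leaving epimers that are hard to separate. Fallback: set both centres by hydrogenation instead. Starting from 21, LiN(SiMe3)2 and Eschenmoser's salt (Me2N=CH2 I) give the bis(dimethylaminomethyl) lactam F4, MeI quaternises both side-chain amines to the bis(trimethylammonium) iodide F5, and NaHCO3 eliminates trimethylamine to the bis(α-methylene) lactam F6. H2 over Pd/C then adds hydrogen to both exocyclic alkenes from the open faces (convex face of lactone D, face anti to C3 on lactone E) and gives 25 directly, bypassing steps 14 and 15.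

Step 9. The base may also deprotonate lactone E or C10, leading to alkylation at C20 or epimerisation of the ethyl-bearing centre. Fallback: Stork enamine alkylation, which needs no strong base. Ketone 14 is condensed with pyrrolidine (cat. TsOH, benzene, water removal) to the less substituted C11–C12 pyrrolidine enamine F7; ethyl bromoacetate in MeCN alkylates C12 to the iminium bromide F8, and aqueous acetate buffer hydrolyses it to 16.

**Further compounds**

F1 | step 8 | (S)-5-[(1S,3E,5Z)-1-azido-5-(triisopropylsilyloxy)octa-3,5-dien-1-yl]dihydrofuran-2(3H)-one | CC/C=C(O[Si](C(C)C)(C(C)C)C(C)C)/C=C/C[C@H](N=[N+]=[N-])[C@@H]1CCC(=O)O1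
F2 | step 8 | isolated Diels–Alder adduct (as 12, with triisopropylsilyl enol ether) | CC[C@@H]1[C@H]2[C@H](O[Si](C)(C)C(C)(C)C)CCC(=O)[C@H]2[C@H](C[C@H](N=[N+]=[N-])[C@@H]2CCC(=O)O2)C=C1O[Si](C(C)C)(C(C)C)C(C)C
F3 | step 8 | tricyclic lactam with C11–C12 triisopropylsilyl enol ether | CC[C@@H]1[C@H]2[C@H](O[Si](C)(C)C(C)(C)C)CCC(=O)N3[C@H]2[C@H](C[C@H]3[C@@H]2CCC(=O)O2)C=C1O[Si](C(C)C)(C(C)C)C(C)C
F4 | step 15 | 13,20-bis(dimethylaminomethyl) analogue of 21 | CC[C@@H]1[C@H]2CCCC(=O)N3[C@H]2[C@H](C[C@H]3[C@@H]2C[C@@H](CN(C)C)C(=O)O2)[C@@H]2[C@H]1OC(=O)[C@H]2CN(C)C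
F5 | step 15 | bis(trimethylammoniomethyl) diiodide from F4 | [I-].[I-].CC[C@@H]1[C@H]2CCCC(=O)N3[C@H]2[C@H](C[C@H]3[C@@H]2C[C@@H](C[N+](C)(C)C)C(=O)O2)[C@@H]2[C@H]1OC(=O)[C@H]2C[N+](C)(C)C
F6 | step 15 | 13,20-bis(methylene) lactam | CC[C@@H]1[C@H]2CCCC(=O)N3[C@H]2[C@H](C[C@H]3[C@@H]2CC(=C)C(=O)O2)[C@@H]2[C@H]1OC(=O)C2=C
F7 | step 9 | C11–C12 pyrrolidine enamine of 14 | CC[C@@H]1[C@H]2[C@H](O[Si](C)(C)C(C)(C)C)CCC(=O)N3[C@H]2[C@H](C[C@H]3[C@@H]2CCC(=O)O2)C=C1N1CCCC1
F8 | step 9 | C12-alkylated C11 pyrrolidinium (iminium) bromide | [Br-].CC[C@@H]1[C@H]2[C@H](O[Si](C)(C)C(C)(C)C)CCC(=O)N3[C@H]2[C@H](C[C@H]3[C@@H]2CCC(=O)O2)[C@@H](CC(=O)OCC)C1=[N+]1CCCC1
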